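**Plan**
- The target is a trimer of 8-methoxy-1-naphthol: central unit B carries outer unit A at C2 and outer unit C at C4. In A and C (numbered as naphthols), C4 holds the bond to B, C2 and C3 bear only hydrogen, and C1(OH) lies peri to C8(OMe). C4 can therefore start as a diarylmethane carbon, C1 as an ester carbon on the methoxybenzene ring, and C2–C3 as a two-carbon acceptor.
- Retrosynthesis: cut the O–CH2OMe bond on ring B first. Then cut C4–C3 and C2–C1 in both outer units at once, which leaves a bis(diarylmethane) diester and two molecules of phenyl vinyl sulfoxide (an ethyne equivalent). Finally cut the two aryl–CH2 bonds at C2 and C4 of B.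
- Forward: unit B comes intact from 1,8-dihydroxynaphthalene (methylation, dibromination, acetal protection). The benzo rings of A and C come from methyl 2-methoxy-6-methylbenzoate, joined to B by a twofold Negishi coupling. Both phenolic rings of A and C close together in step 6, and acetal cleavage ends the route.
- Stereochemistry: the target has no stereocentre. The transient stereocentres of the annulation vanish on aromatization.

Key step: step 6

Assumption: the two biaryl axes are drawn without configuration and are treated as undefined; the route does not try to control them.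

**Step 1**
Reactants: 1 1,8-dihydroxynaphthalene
Product: 2 8-methoxynaphthalen-1-ol
Conditions: MeI (1.1 equiv), K2CO3, acetone, 50 °C
Reagents that add atoms: iodomethane, CI
Why: Williamson O-methylation: K2CO3 forms only the hydrogen-bond-stabilized monoanion of the peri diol, and after one methylation the remaining hydroxyl is hydrogen-bonded to the new methoxy oxygen and much less acidic, so one equivalent of MeI should stop at the monoether.

**Step 2**
Reactants: 2 8-methoxynaphthalen-1-ol
Product: 3 2,4-dibromo-8-methoxynaphthalen-1-ol
Conditions: NBS (2.05 equiv), dry MeCN, −20 → 0 °C, dark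
Reagents that add atoms: N-bromosuccinimide, O=C1CCC(=O)N1Br
Why: Electrophilic aromatic bromination: the free hydroxyl activates its own ring far more than the methoxy group activates the other, so two equivalents of NBS should enter para (C4) and then ortho (C2) to the hydroxyl, with anhydrous conditions suppressing oxidation to the naphthoquinone.

**Step 3**
Reactants: 3 2,4-dibromo-8-methoxynaphthalen-1-ol
Product: 4 2,4-dibromo-8-methoxy-1-(methoxymethoxy)naphthalene
Conditions: NaH, THF/DMF, 0 °C; MOMCl, 0 → 25 °C
Reagents that add atoms: chloromethyl methyl ether, COCCl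
Why: Williamson-type O-alkylation of the sodium naphthoxide with the small, reactive chloromethyl ether should overcome crowding by the ortho bromine and peri methoxy group, and the acetal formed is stable to the organozinc, LiN(iPr)2 and palladium steps ahead.

**Step 4**
Reactants: 5 methyl 2-methoxy-6-methylbenzoate
Product: 6 methyl 2-(bromomethyl)-6-methoxybenzoate
Conditions: NBS (1.05 equiv), AIBN (cat.), PhCF3, 80 °C
Reagents that add atoms: N-bromosuccinimide, O=C1CCC(=O)N1Br
Why: Wohl–Ziegler radical bromination at the only benzylic methyl group; the ester-deactivated ring resists electrophilic bromination under non-polar radical conditions, and one equivalent of NBS limits dibromination.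

**Step 5**
Reactants: 6 methyl 2-(bromomethyl)-6-methoxybenzoate; 4 2,4-dibromo-8-methoxy-1-(methoxymethoxy)naphthalene
Product: 8 dimethyl 2,2'-{[8-methoxy-1-(methoxymethoxy)naphthalene-2,4-diyl]bis(methylene)}bis(6-methoxybenzoate), via benzylic zinc bromide 7 (not isolated)
Conditions: 6 (2.6 equiv), Zn dust, LiCl, THF, 0 → 25 °C; then 4, Pd(OAc)2 (5 mol%), SPhos (10 mol%), THF, 25 → 55 °C
Reagents that add atoms: none
Why: Direct LiCl-assisted zinc insertion into the benzylic C–Br bond gives an ester-tolerant benzylic zinc bromide, and Negishi cross-coupling under zerovalent palladium with the bulky biaryl phosphine SPhos should substitute both the C4 and the more hindered C2 bromide of 4, the excess zinc reagent driving the second coupling.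

**Step 6**
Reactants: 8 dimethyl 2,2'-{[8-methoxy-1-(methoxymethoxy)naphthalene-2,4-diyl]bis(methylene)}bis(6-methoxybenzoate); 9 phenyl vinyl sulfoxide
Product: 12 4,4'-[8-methoxy-1-(methoxymethoxy)naphthalene-2,4-diyl]bis(8-methoxynaphthalen-1-ol), via bis(2-phenylsulfinyl-1-tetralone) 10 (not isolated), via bis(4H-naphthalen-1-one) 11 (not isolated)
Conditions: LiN(iPr)2 (2.5 equiv), THF, −78 °C; 9 (2.6 equiv), −78 → 0 °C; AcOH; then toluene, 90 °C
Reagents that add atoms: none
Why: Proposed new method: LiN(iPr)2 removes one proton from each diarylmethane CH2 (lateral lithiation; each carbanion is delocalized into two arenes and the ortho ester), each carbanion adds to the β-carbon of phenyl vinyl sulfoxide (C4–C3 bond), and the resulting α-sulfinyl carbanion acylates itself on the neighbouring methyl ester (C2–C1 bond, Claisen condensation) with loss of methoxide, which then deprotonates the β-keto sulfoxide and drives the sequence forward. The closest known reaction types are the Staunton–Weinreb toluate Michael–Claisen annulation and the Hauser sulfoxide annulation, in which the sulfinyl group sits on the donor; a sulfinyl group on the acceptor, a diarylmethyl donor and a twofold version are the extensions proposed. Each of the two rings closes in a 6-exo-trig mode, the carbonyl oxygen lying outside the new six-membered ring. After neutralization, heating the bis(β-keto sulfoxide) 10 should cause thermal syn-elimination of PhSOH across C2–C3, and the 4H-naphthalen-1-ones 11 tautomerize to the naphthols, so no oxidant is needed and the stereocentres of 10 (C2, C4 and sulfur, formed without control as a mixture) are all erased; no stereocentre remains in 12. The step needs site selectivity in deprotonation and the right order of bond formation: the doubly benzylic, ester-flanked CH2 groups are by far the most acidic C–H bonds at −78 °C, and because the sulfinyl carbanion exists only after the conjugate addition and can reach only its own ester through a six-membered transition state, the ester carbon must become C1 next to the methoxy-bearing C8.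

**Step 7**
Reactants: 12 4,4'-[8-methoxy-1-(methoxymethoxy)naphthalene-2,4-diyl]bis(8-methoxynaphthalen-1-ol)
Product: 13 2,4-bis(4-hydroxy-5-methoxynaphthalen-1-yl)-8-methoxynaphthalen-1-ol
Conditions: HCl (cat.), MeOH/THF, 40 °C, under argon
Reagents that add atoms: none
Why: Acid-catalysed acetal cleavage (transacetalization with methanol) removes the methoxymethyl group, while the three aryl methyl ethers and the free naphthols are inert to dilute HCl at this temperature.

**Compound list**
1 | 1,8-dihydroxynaphthalene | Oc1cccc2cccc(O)c12 | starting material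
2 | 8-methoxynaphthalen-1-ol | COc1cccc2cccc(O)c12 | intermediate
3 | 2,4-dibromo-8-methoxynaphthalen-1-ol | Oc1c(Br)cc(Br)c2cccc(OC)c12 | intermediate
4 | 2,4-dibromo-8-methoxy-1-(methoxymethoxy)naphthalene | COCOc1c(Br)cc(Br)c2cccc(OC)c12 | intermediate
5 | methyl 2-methoxy-6-methylbenzoate | COC(=O)c1c(C)cccc1OC | starting material
6 | methyl 2-(bromomethyl)-6-methoxybenzoate | COC(=O)c1c(CBr)cccc1OC | intermediate
7 | [3-methoxy-2-(methoxycarbonyl)benzyl]zinc bromide (formed in the flask, not isolated) | COC(=O)c1c(C[Zn]Br)cccc1OC | intermediate
8 | dimethyl 2,2'-{[8-methoxy-1-(methoxymethoxy)naphthalene-2,4-diyl]bis(methylene)}bis(6-methoxybenzoate) | COCOc1c(Cc2cccc(OC)c2C(=O)OC)cc(Cc2cccc(OC)c2C(=O)OC)c2cccc(OC)c12 | intermediate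
9 | phenyl vinyl sulfoxide (racemic) | C=CS(=O)c1ccccc1 | starting material
10 | 8-methoxy-1-(methoxymethoxy)-2,4-bis[5-methoxy-4-oxo-3-(phenylsulfinyl)-1,2,3,4-tetrahydronaphthalen-1-yl]naphthalene (mixture of diastereomers, not isolated) | COCOc1c(C2CC(S(=O)c3ccccc3)C(=O)c3c(OC)cccc32)cc(C2CC(S(=O)c3ccccc3)C(=O)c3c(OC)cccc32)c2cccc(OC)c12 | intermediate
11 | 8-methoxy-1-(methoxymethoxy)-2,4-bis(5-methoxy-4-oxo-1,4-dihydronaphthalen-1-yl)naphthalene (not isolated) | COCOc1c(C2C=CC(=O)c3c(OC)cccc32)cc(C2C=CC(=O)c3c(OC)cccc32)c2cccc(OC)c12 | intermediate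
12 | 4,4'-[8-methoxy-1-(methoxymethoxy)naphthalene-2,4-diyl]bis(8-methoxynaphthalen-1-ol) | COCOc1c(-c2ccc(O)c3c(OC)cccc23)cc(-c2ccc(O)c3c(OC)cccc23)c2cccc(OC)c12 | intermediate
13 | 2,4-bis(4-hydroxy-5-methoxynaphthalen-1-yl)-8-methoxynaphthalen-1-ol | COc1cccc2c(-c3cc(-c4ccc(O)c5c(OC)cccc45)c4cccc(OC)c4c3O)ccc(O)c12 | target

**Count**
Total steps: 7. Longest linear sequence: 6 steps (steps 1, 2, 3, 5, 6, 7, from 1 to 13); the branch from 5 enters at step 5.

**Steps most likely to fail**

1. Step 6 (proposed new method). The crowded, strongly stabilized diarylmethyl carbanions may add too slowly to the vinyl sulfoxide. Proton transfer may quench the α-sulfinyl carbanion before ring closure. The vinyl sulfoxide may oligomerize, or sulfenic acid-derived species may sulfenylate the electron-rich naphthols during the elimination. The fallback forms the two biaryl bonds directly by known cross-coupling; it sets out from 2 and 4 and returns at 13. Bromination of 2 para to the hydroxyl (NBS, 1 equiv, MeCN, −20 °C) would give 4-bromo-8-methoxynaphthalen-1-ol F1. O-alkylation (NaH, MOMCl, THF/DMF) would give 4-bromo-8-methoxy-1-(methoxymethoxy)naphthalene F2. Miyaura borylation (B2pin2, PdCl2(dppf), KOAc, dioxane, 90 °C) would give 2-[5-methoxy-4-(methoxymethoxy)naphthalen-1-yl]-4,4,5,5-tetramethyl-1,3,2-dioxaborolane F3. Twofold Suzuki–Miyaura coupling of F3 with dibromide 4 (Pd(OAc)2, SPhos, K3PO4, toluene/H2O, 90 °C) would give 8-methoxy-1-(methoxymethoxy)-2,4-bis[5-methoxy-4-(methoxymethoxy)naphthalen-1-yl]naphthalene F4. The conditions of step 7 would then cleave all three acetals and give 13.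

2. Step 5. The coupling may stall after the first substitution because oxidative addition and transmetalation at the C2 bromide, flanked by the acetal, are slow. The benzylic zinc reagent may also be lost to Wurtz-type homocoupling or to lactonization onto its own ester. The fallback reverses the polarity of the coupling; it sets out from 4 and returns at 8. Twofold Miyaura borylation of 4 (B2pin2, PdCl2(dppf), KOAc, dioxane, 90 °C) would give 2,2'-[8-methoxy-1-(methoxymethoxy)naphthalene-2,4-diyl]bis(4,4,5,5-tetramethyl-1,3,2-dioxaborolane) F5. Suzuki–Miyaura benzylation of F5 with bromide 6 (Pd(PPh3)4, K3PO4, toluene/H2O, 80 °C) would give 8.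

3. Step 2. Bromination may spill onto the methoxy-bearing ring (C5, C7), or NBS may oxidize the naphthol to a quinone, giving mixtures instead of clean 2,4-substitution. The fallback deactivates the second ring before halogenation; it sets out from 1 and returns at 4. Monosulfonylation of 1 (TsCl, 1 equiv, K2CO3, acetone) would give 8-hydroxynaphthalen-1-yl 4-methylbenzenesulfonate F6. Bromination can then only take place on the free naphthol ring (NBS, 2 equiv, MeCN, 0 °C), giving 5,7-dibromo-8-hydroxynaphthalen-1-yl 4-methylbenzenesulfonate F7. Acetal protection (NaH, MOMCl) would give 5,7-dibromo-8-(methoxymethoxy)naphthalen-1-yl 4-methylbenzenesulfonate F8. Sulfonate cleavage (KOH, EtOH/H2O, reflux) would give 5,7-dibromo-8-(methoxymethoxy)naphthalen-1-ol F9. Methylation (MeI, K2CO3, DMF) would give 4.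

**Further compounds**
F1 | step 6 | 4-bromo-8-methoxynaphthalen-1-ol | Oc1ccc(Br)c2cccc(OC)c12
F2 | step 6 | 4-bromo-8-methoxy-1-(methoxymethoxy)naphthalene | COCOc1ccc(Br)c2cccc(OC)c12
F3 | step 6 | 2-[5-methoxy-4-(methoxymethoxy)naphthalen-1-yl]-4,4,5,5-tetramethyl-1,3,2-dioxaborolane | COCOc1ccc(B2OC(C)(C)C(C)(C)O2)c2cccc(OC)c12
F4 | step 6 | 8-methoxy-1-(methoxymethoxy)-2,4-bis[5-methoxy-4-(methoxymethoxy)naphthalen-1-yl]naphthalene | COCOc1ccc(-c2cc(-c3ccc(OCOC)c4c(OC)cccc34)c3cccc(OC)c3c2OCOC)c2cccc(OC)c12
F5 | step 5 | 2,2'-[8-methoxy-1-(methoxymethoxy)naphthalene-2,4-diyl]bis(4,4,5,5-tetramethyl-1,3,2-dioxaborolane) | COCOc1c(B2OC(C)(C)C(C)(C)O2)cc(B2OC(C)(C)C(C)(C)O2)c2cccc(OC)c12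
F6 | step 2 | 8-hydroxynaphthalen-1-yl 4-methylbenzenesulfonate | Cc1ccc(cc1)S(=O)(=O)Oc1cccc2cccc(O)c12
F7 | step 2 | 5,7-dibromo-8-hydroxynaphthalen-1-yl 4-methylbenzenesulfonate | Cc1ccc(cc1)S(=O)(=O)Oc1cccc2c(Br)cc(Br)c(O)c12
F8 | step 2 | 5,7-dibromo-8-(methoxymethoxy)naphthalen-1-yl 4-methylbenzenesulfonate | Cc1ccc(cc1)S(=O)(=O)Oc1cccc2c(Br)cc(Br)c(OCOC)c12
F9 | step 2 | 5,7-dibromo-8-(methoxymethoxy)naphthalen-1-ol | Oc1cccc2c(Br)cc(Br)c(OCOC)c12
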